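**Plan**
- Retrosynthesis: the C1 ketone and the ring A phenol next to it are folded back into a 1,2-benzisoxazole. Its ring A–C1 bond and the neighbouring ring A C–O bond are then cut to an aryne and a nitrile oxide, and the chain is cut at C11–aryl (B-alkyl Suzuki–Miyaura).
- Enabling feature: in ring A (the 2,4,6-trihydroxyphenyl ring) the carbon carrying the C1 carbonyl lies ortho to a carbon carrying a phenolic oxygen. That C–C/C–O pair is what the carbon and oxygen termini of a nitrile oxide leave behind after addition across an aryne bond, and the other two ring A oxygens fit a 3,5-dioxygenated benzyne.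
- Forward order: silyl triflate 6 from phenol 1 (steps 1–3); chloro-oxime 13 from ester 7 and bromide 8 (steps 4–7); cycloaddition closes the temporary isoxazole, the only ring formed (step 8); one hydrogenolysis cleaves N–O and all three benzyl ethers, and acid hydrolysis of the ketimine gives the ketone (step 9).
- Stereochemistry: the target has no stereocentre and none is created.

Key step: step 8

Remark: benzyl ethers replace methyl ethers throughout so that the N–O cleavage and all deprotections fall into one hydrogenolysis. Compounds 1, 7 and 8 are taken as commercial. Oxime 12 and chloro-oxime 13 are handled as E/Z mixtures, since both geometries give the same nitrile oxide.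

Step 1
Reactants: 1 3,5-bis(benzyloxy)phenol
Product: 2 3,5-bis(benzyloxy)-2-bromophenol
Conditions: NBS (1.0 equiv), CH2Cl2, –78 °C → rt
Reagents that add atoms: N-bromosuccinimide, O=C1CCC(=O)N1Br
Why: Electrophilic aromatic bromination in a non-polar solvent, where hydrogen bonding of NBS to the phenol should direct bromine to the two equivalent ortho carbons and away from the carbon flanked by two benzyloxy groups, with one equivalent at low temperature limiting dibromination.

Step 2
Reactants: 2 3,5-bis(benzyloxy)-2-bromophenol
Product: 3 [3,5-bis(benzyloxy)-2-bromophenoxy]trimethylsilane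
Conditions: HMDS, THF, reflux; volatiles removed, crude used directly
Reagents that add atoms: hexamethyldisilazane, C[Si](C)(C)N[Si](C)(C)C
Why: O-Silylation of a phenol with hexamethyldisilazane, driven by loss of ammonia and leaving only volatile by-products, so the moisture-sensitive silyl ether can go on without purification.

Step 3
Reactants: 3 [3,5-bis(benzyloxy)-2-bromophenoxy]trimethylsilane
Product: 6 3,5-bis(benzyloxy)-2-(trimethylsilyl)phenyl trifluoromethanesulfonate, via aryllithium 4 (not isolated), via lithium phenoxide 5 (not isolated)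
Conditions: n-BuLi (1.1 equiv), THF, –78 °C; then Tf2O (1.2 equiv), –78 → 0 °C
Reagents that add atoms: trifluoromethanesulfonic anhydride, O=S(=O)(OS(=O)(=O)C(F)(F)F)C(F)(F)F
Why: Bromine–lithium exchange followed by anionic 1,3 O→C silyl migration (retro-Brook rearrangement) should give the ortho-silyl phenoxide, which is trapped on oxygen by Tf2O in the standard route to ortho-silylaryl triflates; at –78 °C the exchange should outrun deprotonation of the benzylic ether positions.

Step 4
Reactants: 7 methyl undec-10-enoate; 8 1-(benzyloxy)-2-bromobenzene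
Product: 10 methyl 11-[2-(benzyloxy)phenyl]undecanoate, via alkylborane 9 (not isolated)
Conditions: 9-BBN (1.1 equiv), THF, 0 °C → rt; then 8, Pd(dppf)Cl2 (3 mol %), K2CO3, DMF, 50 °C
Reagents that add atoms: none
Why: Anti-Markovnikov hydroboration of the terminal alkene and B-alkyl Suzuki–Miyaura coupling (oxidative addition of zerovalent palladium into the aryl bromide, base-assisted transmetalation of the primary alkyl group, reductive elimination), run with carbonate in DMF so that the methyl ester survives.

Step 5
Reactants: 10 methyl 11-[2-(benzyloxy)phenyl]undecanoate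
Product: 11 11-[2-(benzyloxy)phenyl]undecanal
Conditions: i-Bu2AlH (1.05 equiv), CH2Cl2, –78 °C; MeOH, then aqueous Rochelle salt
Reagents that add atoms: none
Why: Partial reduction of an ester with i-Bu2AlH, in which the aluminium hemiacetal persists at –78 °C and collapses to the aldehyde only on work-up, so that a second hydride transfer is avoided.

Step 6
Reactants: 11 11-[2-(benzyloxy)phenyl]undecanal
Product: 12 11-[2-(benzyloxy)phenyl]undecanal oxime (E/Z mixture)
Conditions: NH2OH·HCl, NaOAc, EtOH–H2O, rt
Reagents that add atoms: hydroxylamine hydrochloride, NO.Cl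
Why: Condensation of an unhindered aliphatic aldehyde with hydroxylamine under acetate buffering (oxime formation), to which no other group in the molecule responds.

Step 7
Reactants: 12 11-[2-(benzyloxy)phenyl]undecanal oxime
Product: 13 11-[2-(benzyloxy)phenyl]-N-hydroxyundecanimidoyl chloride
Conditions: NCS (1.05 equiv), DMF, 0 °C → rt; extractive work-up, used crude
Reagents that add atoms: N-chlorosuccinimide, O=C1CCC(=O)N1Cl
Why: Chlorination of an aldoxime at carbon with NCS in DMF gives the hydroximoyl chloride, and without acid catalysis the monoalkoxy arene should not be ring-chlorinated at this temperature.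

Step 8
Reactants: 6 3,5-bis(benzyloxy)-2-(trimethylsilyl)phenyl trifluoromethanesulfonate; 13 11-[2-(benzyloxy)phenyl]-N-hydroxyundecanimidoyl chloride
Product: 16 4,6-bis(benzyloxy)-3-{10-[2-(benzyloxy)phenyl]decyl}-1,2-benzoxazole, via aryne 14 (not isolated), via nitrile oxide 15 (not isolated)
Conditions: CsF (5 equiv), MeCN, rt; 13 in MeCN added by syringe pump over 3 h to 6 (1.5 equiv)
Reagents that add atoms: none
Why: Fluoride attacks silicon in 6 and triflate leaves from the neighbouring carbon to give aryne 14, while fluoride acting as a base removes HCl from 13 to give nitrile oxide 15, which slow addition keeps dilute so that dimerization to the furoxan should lag behind trapping. The two partners then join in a concerted, asynchronous (3+2) dipolar cycloaddition, the known fluoride-induced aryne–nitrile oxide route to 1,2-benzisoxazoles. The isoxazole ring closes by this intermolecular cycloaddition, the dipole carbon bonding to the former silyl-bearing carbon (the ring A–C1 bond) and the dipole oxygen to the former triflate-bearing carbon (the ring A C–O bond). No stereocentre is formed. The selectivity needed is regiochemical: the benzyloxy group beside the aryne bond withdraws inductively and distorts the aryne so that the remote carbon becomes the more electrophilic one, which should draw the nucleophilic oxygen terminus there and leave the carbon terminus next to the benzyloxy group, against a steric preference for the opposite sense. This orientation places C1 between two oxygenated carbons with the third oxygen para, the pattern of ring A.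

Step 9
Reactants: 16 4,6-bis(benzyloxy)-3-{10-[2-(benzyloxy)phenyl]decyl}-1,2-benzoxazole
Product: 18 11-(2-hydroxyphenyl)-1-(2,4,6-trihydroxyphenyl)undecan-1-one, via ketimine 17 (not isolated)
Conditions: H2 (1 atm), 10% Pd/C, EtOAc–MeOH, rt; filter; then 1 M HCl, THF, 50 °C
Reagents that add atoms: water, O
Why: Catalytic hydrogenolysis should cleave the weak N–O bond of the 1,2-benzisoxazole and the three benzyl ethers in one operation, stopping at the hydrogen-bonded ortho-hydroxyaryl ketimine (a vinylogous amide that resists further reduction), which warm dilute acid then hydrolyses to the ketone as in the work-up of a Hoesch reaction.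

**Compound list**
1 | 3,5-bis(benzyloxy)phenol | Oc1cc(OCc2ccccc2)cc(OCc2ccccc2)c1 | starting material
2 | 3,5-bis(benzyloxy)-2-bromophenol | Oc1cc(OCc2ccccc2)cc(OCc2ccccc2)c1Br | intermediate
3 | [3,5-bis(benzyloxy)-2-bromophenoxy]trimethylsilane | C[Si](C)(C)Oc1cc(OCc2ccccc2)cc(OCc2ccccc2)c1Br | intermediate
4 | [2,4-bis(benzyloxy)-6-(trimethylsilyloxy)phenyl]lithium | [Li]c1c(O[Si](C)(C)C)cc(OCc2ccccc2)cc1OCc1ccccc1 | intermediate (not isolated)
5 | lithium 3,5-bis(benzyloxy)-2-(trimethylsilyl)phenoxide | [Li+].[O-]c1cc(OCc2ccccc2)cc(OCc2ccccc2)c1[Si](C)(C)C | intermediate (not isolated)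
6 | 3,5-bis(benzyloxy)-2-(trimethylsilyl)phenyl trifluoromethanesulfonate | C[Si](C)(C)c1c(OS(=O)(=O)C(F)(F)F)cc(OCc2ccccc2)cc1OCc1ccccc1 | intermediate
7 | methyl undec-10-enoate | C=CCCCCCCCCC(=O)OC | starting material
8 | 1-(benzyloxy)-2-bromobenzene | Brc1ccccc1OCc1ccccc1 | starting material
9 | methyl 11-(9-borabicyclo[3.3.1]nonan-9-yl)undecanoate | COC(=O)CCCCCCCCCCB1C2CCCC1CCC2 | intermediate (not isolated)
10 | methyl 11-[2-(benzyloxy)phenyl]undecanoate | COC(=O)CCCCCCCCCCc1ccccc1OCc1ccccc1 | intermediate
11 | 11-[2-(benzyloxy)phenyl]undecanal | O=CCCCCCCCCCCc1ccccc1OCc1ccccc1 | intermediate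
12 | 11-[2-(benzyloxy)phenyl]undecanal oxime (E/Z mixture) | ON=CCCCCCCCCCCc1ccccc1OCc1ccccc1 | intermediate
13 | 11-[2-(benzyloxy)phenyl]-N-hydroxyundecanimidoyl chloride | ON=C(Cl)CCCCCCCCCCc1ccccc1OCc1ccccc1 | intermediate
14 | 3,5-bis(benzyloxy)benzyne (3,5-bis(benzyloxy)-1,2-didehydrobenzene) | C1#CC(OCc2ccccc2)=CC(OCc2ccccc2)=C1 | intermediate (not isolated)
15 | 11-[2-(benzyloxy)phenyl]undecanenitrile oxide | [O-][N+]#CCCCCCCCCCCc1ccccc1OCc1ccccc1 | intermediate (not isolated)
16 | 4,6-bis(benzyloxy)-3-{10-[2-(benzyloxy)phenyl]decyl}-1,2-benzoxazole | C(Oc1cc(OCc2ccccc2)c2c(CCCCCCCCCCc3ccccc3OCc3ccccc3)noc2c1)c1ccccc1 | intermediate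
17 | 2-[11-(2-hydroxyphenyl)undecanimidoyl]benzene-1,3,5-triol | N=C(CCCCCCCCCCc1ccccc1O)c1c(O)cc(O)cc1O | intermediate (not isolated)
18 | 11-(2-hydroxyphenyl)-1-(2,4,6-trihydroxyphenyl)undecan-1-one | O=C(CCCCCCCCCCc1ccccc1O)c1c(O)cc(O)cc1O | target

**Step count and risks**
Total steps: 9. Longest linear sequence: 6 steps (7 → 10 → 11 → 12 → 13 → 16 → 18; steps 4–9). The aryne branch (steps 1–3) joins at step 8.

Steps most likely to fail:

1. Step 8. The dipole may add across the aryne bond in the reverse sense if the steric preference outweighs the inductive distortion, and the aliphatic nitrile oxide may dimerize before it meets the aryne. The fallback sets out from aldehyde 11 and makes the ring A–C1 bond by carbonyl addition, where the symmetry of the arene removes the regiochemical question. 1,3,5-Trimethoxybenzene would be lithiated (n-BuLi, TMEDA, THF, 0 °C) to (2,4,6-trimethoxyphenyl)lithium F1, which should add to 11 at –78 °C to give racemic 11-[2-(benzyloxy)phenyl]-1-(2,4,6-trimethoxyphenyl)undecan-1-ol F2. Oxidation with Dess–Martin periodinane (NaHCO3, CH2Cl2) would give 11-[2-(benzyloxy)phenyl]-1-(2,4,6-trimethoxyphenyl)undecan-1-one F3. BBr3 (CH2Cl2, –78 °C → rt) would then cleave the three methyl ethers and the benzyl ether, coming back to the route at target 18.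

2. Step 9. Hydrogenation may run past the ketimine to the benzylic amine, or debenzylation may stall on a poisoned catalyst. The fallback sets out from benzisoxazole 16 and avoids hydrogen. Mo(CO)6 in MeCN–H2O at reflux should cleave the N–O bond by the metal-carbonyl reduction known for isoxazoles, giving 3,5-bis(benzyloxy)-2-{11-[2-(benzyloxy)phenyl]undecanimidoyl}phenol F4. Dilute HCl on work-up would hydrolyse this to 1-[2,4-bis(benzyloxy)-6-hydroxyphenyl]-11-[2-(benzyloxy)phenyl]undecan-1-one F5. BCl3 with pentamethylbenzene as cation scavenger (CH2Cl2, –78 °C) would then remove the three benzyl ethers, coming back to the route at target 18.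

3. Step 1. Bromination may occur at the carbon between the two benzyloxy groups or twice, both of which spoil the later silyl migration. The fallback sets out from phenol 1 and places silicon by directed ortho-metalation. Et2NCOCl and K2CO3 (MeCN, reflux) would give 3,5-bis(benzyloxy)phenyl N,N-diethylcarbamate F6. s-BuLi/TMEDA (THF, –78 °C) should lithiate the carbon flanked by the carbamate and a benzyloxy group to give [2,4-bis(benzyloxy)-6-(diethylcarbamoyloxy)phenyl]lithium F7. Me3SiCl would trap this as 3,5-bis(benzyloxy)-2-(trimethylsilyl)phenyl N,N-diethylcarbamate F8. LiAlH4 (THF, reflux) would cleave the carbamate to 3,5-bis(benzyloxy)-2-(trimethylsilyl)phenol F9, and Tf2O with pyridine (CH2Cl2, 0 °C) would triflate it, coming back to the route at silyl triflate 6.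

**Further compounds**
F1 | step 8 | (2,4,6-trimethoxyphenyl)lithium | [Li]c1c(OC)cc(OC)cc1OC
F2 | step 8 | 11-[2-(benzyloxy)phenyl]-1-(2,4,6-trimethoxyphenyl)undecan-1-ol (racemic) | COc1cc(OC)c(C(O)CCCCCCCCCCc2ccccc2OCc2ccccc2)c(OC)c1
F3 | step 8 | 11-[2-(benzyloxy)phenyl]-1-(2,4,6-trimethoxyphenyl)undecan-1-one | COc1cc(OC)c(C(=O)CCCCCCCCCCc2ccccc2OCc2ccccc2)c(OC)c1
F4 | step 9 | 3,5-bis(benzyloxy)-2-{11-[2-(benzyloxy)phenyl]undecanimidoyl}phenol | N=C(CCCCCCCCCCc1ccccc1OCc1ccccc1)c1c(O)cc(OCc2ccccc2)cc1OCc1ccccc1
F5 | step 9 | 1-[2,4-bis(benzyloxy)-6-hydroxyphenyl]-11-[2-(benzyloxy)phenyl]undecan-1-one | O=C(CCCCCCCCCCc1ccccc1OCc1ccccc1)c1c(O)cc(OCc2ccccc2)cc1OCc1ccccc1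
F6 | step 1 | 3,5-bis(benzyloxy)phenyl N,N-diethylcarbamate | CCN(CC)C(=O)Oc1cc(OCc2ccccc2)cc(OCc2ccccc2)c1
F7 | step 1 | [2,4-bis(benzyloxy)-6-(diethylcarbamoyloxy)phenyl]lithium | CCN(CC)C(=O)Oc1cc(OCc2ccccc2)cc(OCc2ccccc2)c1[Li]
F8 | step 1 | 3,5-bis(benzyloxy)-2-(trimethylsilyl)phenyl N,N-diethylcarbamate | CCN(CC)C(=O)Oc1cc(OCc2ccccc2)cc(OCc2ccccc2)c1[Si](C)(C)C
F9 | step 1 | 3,5-bis(benzyloxy)-2-(trimethylsilyl)phenol | Oc1cc(OCc2ccccc2)cc(OCc2ccccc2)c1[Si](C)(C)C
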